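The data come from a simulation for an exercise.

At late times the maple run decayed like a discharging capacitor: the intermediate fell from 71% of the substrate charged at 1.00 h to 29% at 4.00 h. From these two readings I took the loss time, the time constant of that tail, as 3.35 h. By 0.333 h, intermediate and target together had reached 63.0% in the readings, so I read the substrate's pseudo-first-order time constant in maple as about 0.335 h. That is far shorter than the loss time, so I treated it as a correction.

| setting | maple | oak | cedar | alder | north-east | north-west | south | south-east |
|---|---|---|---|---|---|---|---|---|
| substrate | 0.12 M | 0.12 M | 0.12 M | 0.18 M | 0.12 M | 0.12 M | 0.12 M | 0.12 M |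
| partner | 0.36 M | 0.24 M | 0.54 M | 0.36 M | 0.360 M (fed, over 4.00 h) | 0.360 M | 0.360 M | 0.360 M |
| remark | run made earlier | run made earlier | run made earlier | run made earlier | all but partner at the start; partner goes in evenly over 4.00 h, the run ends at 4.0 h | everything together in a closed stirred flask, run for 4.0 h | a single well-mixed tank run continuously and read at steady state, 4.0 h in it on average | a single well-mixed tank run continuously and read at steady state, 20.0 h in it on average |
| time |  |  |  |  | 4.0 h | 4.0 h |  |  |

| run | time / h | intermediate / % | target / % |
|---|---|---|---|
| maple | 0.333 | 57 | 6 |
| maple | 1.00 | 71 | 19 |
| maple | 2.00 | 51 | 35 |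
| maple | 3.00 | 41 | 33 |
| maple | 4.00 | 29 | 26 |
| oak | 0.200 | 35 | 4 |
| oak | 0.667 | 58 | 12 |
| oak | 1.00 | 58 | 22 |
| oak | 1.50 | 57 | 23 |
| oak | 2.50 | 46 | 33 |
| cedar | 0.500 | 72 | 10 |
| cedar | 1.00 | 71 | 26 |
| cedar | 1.33 | 56 | 27 |
| cedar | 2.00 | 48 | 31 |
| cedar | 2.50 | 39 | 35 |
| alder | 0.200 | 43 | 5 |
| alder | 0.333 | 55 | 7 |
| alder | 0.667 | 67 | 14 |
| alder | 1.33 | 59 | 31 |
| alder | 2.50 | 43 | 30 |

(standard deviation of a reading: 2 percentage points)

- the stated concentrations are those of everything mixed, before any reaction; amounts are the same in each set-up
- the feed brings no volume worth counting
- the earlier runs were made in a closed, stirred flask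

- the set-up with the highest amount of intermediate at the outlet or at the end, in percent of the substrate put in ("none" if the first two lie within 2 percentage points) (north-east / north-west / south / south-east / none)
- amount of intermediate at the outlet or at the end, in percent of the substrate put in, north-east
- amount of intermediate at the outlet or at the end, in percent of the substrate put in, north-west
- amount of intermediate at the outlet or at the end, in percent of the substrate put in, south
- amount of intermediate at the outlet or at the end, in percent of the substrate put in, south-east

In north-east, taking one partner per substrate, enough partner to match the charge has entered by 1.33 h. In one extreme, partner reacts on entry, intermediate forms evenly over that span, and averaging its survival over the loss time gives 37.2%. In the other, formation spreads evenly over the whole feed, giving 58.4%. I expected north-east between them, because a portion of partner meeting the full substrate lasts about 1.00 h, shorter than the feed but not negligible beside 1.33 h. I committed to the middle, 47.8%.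

For a well-mixed tank at steady state I assumed a first-order loss, so I divided what it forms by one plus residence time over loss time, and I took the fraction of substrate converted as one over one plus that substrate time constant over residence time. That gave me 42.1% for south and 14.1% for south-east, while maple's last reading stood for north-west.

The forecast named north-east, with 44%, 28%, 36% and 11.5% for north-east, north-west, south and south-east, saying “Summing the surviving slices gives about 44%”. My north-east figure stood above its figure.

North-east gave 43.1%, ahead of north-west at 30.2%, south at 37.8% and south-east at 14.0%.

    substrate + partner → intermediate + by-product (k = 10.1 /M/h)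
    intermediate ⇌ target (K = 1.62, k = 0.494 /h)
    intermediate ⇌ isomer of the product A (K = 3.03, k = 0.0236 /h)
    target ⇌ isomer of the product B (K = 17.0, k = 0.105 /h)
    target → over-reaction product (k = 0.257 /h)

Partner in north-east peaked at twice the substrate charge. On the loss clock, north-east's result corresponds to an age of 2.82 h, and north-west's to 4.01 h. South-east left 2.00% of its substrate, so the tank rule with that loss time gives 14.1%, and that tank read 14.0%.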